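**Retrosynthetic overview**

1. Feature used: in ring B the quaternary C10 (methyl C14) lies next to C5 (trans H), and C5 lies next to the oxygenated C6. C14 and H5 are treated as the two ends of one CH2 added across a C5=C10 alkene from the face of the C6 oxygen.
2. C6 cinnamate ⇐ alkoxide of the 6β-hydroxy carboxylate ⇐ 15,6β-lactone (fixes C4) ⇐ 6β-alcohol ⇐ 6-ketone.
3. 6-Ketone with C14 methyl ⇐ Li/NH3 cleavage of C5–C14 in a cyclopropyl ketone ⇐ hydroxyl-directed CH2 transfer to the C5=C10 octalinol 13 (forms C10–C14 and C5–C14).
4. 13 ⇐ enone 12 by ketone hydrogenation with dynamic resolution (C6, C7) ⇐ Birch reduction of the 8-methoxytetralin acid 8.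
5. 8 ⇐ Friedel–Crafts closure of ring A on a 2-arylglutaric acid ⇐ α-arylation of di-tert-butyl glutarate with the bromide from ortho-lithiated 2-isopropylanisole. Ring order: ring B (the arene), ring A, cyclopropane, lactone.

Key step: step 8

Remark on numbering: eudesmane locants are used for the bicyclic compounds (ring A = C1–C5 + C10, ring B = C5–C10, C14 = methyl on C10, C15 = carboxyl carbon on C4); β is the face that carries C14. In the naphthalene names C1 = C4, C8a = C5, C8 = C6, C7 = C7, C4a = C10.

Remark on C4: compounds 5–12 are racemic, and 13–18 are deliberate 1:1 pairs of C4 epimers. C4 exerts no control before step 10 and is fixed in step 12. The carboxyl is carried as the tert-butyl ester because a methyl ester cis to the C6 oxygen is set up to close the γ-lactone before the hydroxyl has done its directing work.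

Assumption: the hydrogenation in step 7 is analogous to the cis-selective reduction of 2-isopropylcyclohexanone; the hand of the catalyst would be settled by one calibration run, checked on 13 by Mosher ester analysis before scale-up.

**Route**

Step 1
Reactants: 1 2-isopropylanisole
Product: 3 1-bromo-3-isopropyl-2-methoxybenzene, via aryllithium 2 (not isolated)
Conditions: n-BuLi, TMEDA, Et2O, 0 °C to rt; then BrCH2CH2Br, −78 °C to rt
Reagents that add atoms: 1,2-dibromoethane, BrCCBr
Why: Directed ortho-metalation: the methoxy oxygen guides n-BuLi/TMEDA to its only free ortho carbon (the isopropyl methine is not lithiated without a superbase), and bromine–lithium exchange with the vicinal dibromide traps the aryllithium as the bromide with loss of ethene.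

Step 2
Reactants: 3 1-bromo-3-isopropyl-2-methoxybenzene; 4 di-tert-butyl glutarate
Product: 5 di-tert-butyl 2-(3-isopropyl-2-methoxyphenyl)pentanedioate (racemic)
Conditions: LiNCy2 (from Cy2NH and n-BuLi), Pd(dba)2 (2 mol%), P(t-Bu)3 (2 mol%), toluene, rt; excess of 4
Reagents that add atoms: none
Why: Palladium-catalysed α-arylation of an ester enolate (Buchwald–Hartwig type): the lithium enolate of the hindered tert-butyl ester does not self-condense, the two ends of 4 are equivalent so one constitution results, and the new C4 stereocentre is left racemic on purpose.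

Step 3
Reactants: 5 di-tert-butyl 2-(3-isopropyl-2-methoxyphenyl)pentanedioate
Product: 7 7-isopropyl-8-methoxy-4-oxo-1,2,3,4-tetrahydronaphthalene-1-carboxylic acid (racemic), via diacid 6 (not isolated)
Conditions: HCl (4 M in 1,4-dioxane), rt; evaporate; then Eaton's reagent (P2O5 in MeSO3H), 45 °C
Reagents that add atoms: none
Why: Acidolysis of the tert-butyl esters followed by intramolecular Friedel–Crafts acylation closes ring A as a six-membered ketone: only the distal carboxyl can reach the ring, the single free ortho position (C10, para to isopropyl) is the only site of attack, and the methyl ether and the arylacetic acid should survive Eaton's reagent at this temperature.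

Step 4
Reactants: 7 7-isopropyl-8-methoxy-4-oxo-1,2,3,4-tetrahydronaphthalene-1-carboxylic acid
Product: 8 7-isopropyl-8-methoxy-1,2,3,4-tetrahydronaphthalene-1-carboxylic acid (racemic)
Conditions: H2 (4 atm), Pd/C (10%), AcOH, HClO4 (cat.), 50 °C
Reagents that add atoms: none
Why: Acid-promoted hydrogenolysis of the benzylic ketone over palladium (ketone to benzylic alcohol to methylene) removes the oxygen used for ring closure without touching the arene, the ether or the acid.

Step 5
Reactants: 8 7-isopropyl-8-methoxy-1,2,3,4-tetrahydronaphthalene-1-carboxylic acid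
Product: 11 7-isopropyl-8-oxo-1,2,3,4,5,6,7,8-octahydronaphthalene-1-carboxylic acid (racemic at C4; C7 labile), via diene acid 9 (not isolated), via deconjugated ketone 10 (not isolated)
Conditions: Li, NH3(l), THF, t-BuOH, −78 to −33 °C; NH4Cl; then 2 M HCl, THF, 40 °C
Reagents that add atoms: water, O
Why: Birch reduction of the anisole ring followed by enol ether hydrolysis: the carboxylate is inert to the metal, protons go to C8 (the only unsubstituted carbon ortho or meta to oxygen) and to C5 para to it so that OMe and isopropyl stay on a double bond, and aqueous acid then frees the C6 ketone and moves the C9=C10 alkene into conjugation to give the more stable C5=C10 enone; C7 forms as a labile, uncontrolled centre.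

Step 6
Reactants: 11 7-isopropyl-8-oxo-1,2,3,4,5,6,7,8-octahydronaphthalene-1-carboxylic acid
Product: 12 tert-butyl 7-isopropyl-8-oxo-1,2,3,4,5,6,7,8-octahydronaphthalene-1-carboxylate (racemic at C4; C7 labile)
Conditions: tert-butyl 2,2,2-trichloroacetimidate, BF3·OEt2 (cat.), CH2Cl2/cyclohexane, rt
Reagents that add atoms: tert-butyl 2,2,2-trichloroacetimidate, CC(C)(C)OC(=N)C(Cl)(Cl)Cl
Why: Acid-catalysed tert-butylation of the carboxylic acid by the trichloroacetimidate (tert-butyl cation transfer); this ester is chosen because it resists attack by a neighbouring C6 alkoxide, transesterification in step 7 and dissolving metal in step 10.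

Step 7
Reactants: 12 tert-butyl 7-isopropyl-8-oxo-1,2,3,4,5,6,7,8-octahydronaphthalene-1-carboxylate
Product: 13 tert-butyl (1RS,7S,8R)-8-hydroxy-7-isopropyl-1,2,3,4,5,6,7,8-octahydronaphthalene-1-carboxylate (6β-OH cis to 7β-isopropyl; pair of C4 epimers)
Conditions: H2 (8 atm), RuCl2(binap)(dpen) (0.5 mol%; the unlike binap/dpen diastereomer, enantiomer as required for (7S,8R)-13), t-BuOK (5 mol%), i-PrOH, 25 °C
Reagents that add atoms: none
Why: Noyori asymmetric hydrogenation with dynamic kinetic resolution: the alkoxide base interconverts the C7 epimers through the cross-conjugated enolate while the chiral ruthenium hydride reduces only the carbonyl of the matched epimer, hydride arriving anti to isopropyl, so C6 (R) and C7 (S) are set together as the cis pair by the catalyst, the tetrasubstituted alkene is untouched, and C4, whose hydrogen lies in the alkene plane and is not activated, stays as it is.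

Step 8
Reactants: 13 tert-butyl (1RS,7S,8R)-8-hydroxy-7-isopropyl-1,2,3,4,5,6,7,8-octahydronaphthalene-1-carboxylate
Product: 15 tert-butyl (4RS,5R,6R,7S,10R)-6β-hydroxy-7β-isopropyl-5β,10β-methanodecalin-4-carboxylate (eudesmane locants; cyclopropane C5–C10–C14 syn to OH), via zinc alkoxide 14 (not isolated)
Conditions: Zn(CH2I)2·DME (from Et2Zn, CH2I2, DME; 4 equiv), CH2Cl2, −15 °C to rt; aq NH4Cl
Reagents that add atoms: diiodomethane, ICI
Why: The alcohol protonates one Zn–CH2I bond to give the iodomethylzinc alkoxide 14, whose carbenoid carbon is held over the C5=C10 π bond and adds to both alkene carbons at once through the butterfly transition state while iodide moves to zinc. The closest known reaction type is the hydroxyl-directed Simmons–Smith cyclopropanation (Furukawa reagent) of cyclic allylic alcohols, which is established for ring-fusion tetrasubstituted octalinols of this kind. The three-membered ring C5–C10–C14 is closed by a concerted suprafacial [2+1] methylene transfer that forms C10–C14 and C5–C14 together. C5 and C10 are both set by the C6 carbinol: the O–Zn tether can only reach the face that carries the oxygen, so C14 ends up β at both carbons (5R,10R) whatever the configuration at C4 or C7. The step needs complete facial selectivity and enough reactivity at a tetrasubstituted alkene; the first is secured by the tether and the pseudo-axial C6–O bond, the second by the electron-rich alkene and intramolecular delivery, with the equatorial C7 isopropyl group leaving the path from oxygen open in either C4 epimer. DME tempers the zinc iodide formed so that the tert-butyl ester should not be cleaved.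

Step 9
Reactants: 15 tert-butyl (4RS,5R,6R,7S,10R)-6β-hydroxy-7β-isopropyl-5β,10β-methanodecalin-4-carboxylate
Product: 16 tert-butyl (4RS,5R,7S,10R)-7β-isopropyl-6-oxo-5β,10β-methanodecalin-4-carboxylate (eudesmane locants)
Conditions: Dess–Martin periodinane, pyridine, CH2Cl2, 0 °C to rt
Reagents that add atoms: none
Why: Dess–Martin oxidation of the secondary cyclopropylcarbinol under pyridine buffer gives the ketone without acid that could open the cyclopropylcarbinyl system; the C6 stereocentre is given up on purpose once it has set C10.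

Step 10
Reactants: 16 tert-butyl (4RS,5R,7S,10R)-7β-isopropyl-6-oxo-5β,10β-methanodecalin-4-carboxylate
Product: 19 tert-butyl (1R,4aR,7S,8aS)-7-isopropyl-4a-methyl-8-oxodecahydronaphthalene-1-carboxylate (eudesmane 4R,5S,7S,10R; trans-fused; ester 4α equatorial), via lithium enolate 17 (not isolated), via epimeric ketones 18 (not isolated)
Conditions: Li (2.5 equiv), NH3(l)/THF, −78 °C, 15 min; solid NH4Cl; then t-BuOK (0.5 equiv), t-BuOH, 70 °C
Reagents that add atoms: none
Why: Dissolving-metal reduction of a cyclopropyl ketone: electron transfer to the carbonyl breaks C5–C14, the external cyclopropane bond that lies parallel to the carbonyl π system, the primary carbanion is protonated by ammonia to the C10 methyl and the C5 enolate 17 is protonated on quench, after which base equilibrates C5 (trans ring fusion, H5 α), C7 (isopropyl equatorial) and C4 (ester equatorial, α) to the all-equatorial trans-decalone.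

Step 11
Reactants: 19 tert-butyl (1R,4aR,7S,8aS)-7-isopropyl-4a-methyl-8-oxodecahydronaphthalene-1-carboxylate
Product: 20 tert-butyl (1R,4aR,7S,8R,8aS)-8-hydroxy-7-isopropyl-4a-methyldecahydronaphthalene-1-carboxylate (6β axial OH)
Conditions: LiBH(s-Bu)3, THF, −78 to −20 °C; MeOH, aq NH4Cl
Reagents that add atoms: none
Why: Ketone reduction with a bulky trialkylborohydride: the axial C10 methyl blocks the β face, so hydride comes from the α (equatorial) side and gives the axial 6β alcohol (6R); the tert-butyl ester is not reduced at low temperature and, being equatorial, cannot reach the hydroxyl.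

Step 12
Reactants: 20 tert-butyl (1R,4aR,7S,8R,8aS)-8-hydroxy-7-isopropyl-4a-methyldecahydronaphthalene-1-carboxylate
Product: 22 (4S,5S,6R,7S,10R)-eudesman-15,6β-olide (γ-lactone C15(=O)–O–C6), via axial ester alkoxide 21 (not isolated)
Conditions: t-BuOK (3 equiv), THF/t-BuOH, 65 °C; aq NH4Cl
Reagents that add atoms: none
Why: Base-mediated epimerisation and lactonisation (thermodynamic relay): tert-butoxide reversibly enolises the ester, and only the axial 4β epimer 21 can be attacked by the syn-axial 6β alkoxide, so all material should drain into the cis-bridged γ-lactone and C4 is fixed as S.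

Step 13
Reactants: 22 (4S,5S,6R,7S,10R)-eudesman-15,6β-olide
Product: 23 potassium (1S,4aR,7S,8R,8aS)-8-hydroxy-7-isopropyl-4a-methyldecahydronaphthalene-1-carboxylate
Conditions: KOH (1.0 equiv), THF/H2O, 60 °C; evaporate; dry by toluene azeotrope
Reagents that add atoms: potassium hydroxide, [K+].[OH-]
Why: Saponification of the γ-lactone by acyl–oxygen cleavage leaves C4 and C6 untouched; the product is kept as the potassium salt because the free hydroxy acid would close again.

Step 14
Reactants: 23 potassium (1S,4aR,7S,8R,8aS)-8-hydroxy-7-isopropyl-4a-methyldecahydronaphthalene-1-carboxylate; 24 1-[(E)-cinnamoyl]imidazole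
Product: 27 (1S,4aR,7S,8R,8aS)-7-isopropyl-4a-methyl-8-{[(E)-3-phenylprop-2-enoyl]oxy}decahydronaphthalene-1-carboxylic acid (target; eudesmane 4S,5S,6R,7S,10R), via dipotassium salt 25 (not isolated), via potassium carboxylate 26 (not isolated)
Conditions: KN(SiMe3)2 (1.1 equiv), 18-crown-6, THF, −78 °C; then 24, −78 to 0 °C; then cold 1 M HCl
Reagents that add atoms: none
Why: Acylation of an alkoxide by an N-acylimidazole: KN(SiMe3)2 deprotonates the 6β hydroxyl and the alkoxide attacks the acylimidazole, while the carboxylate, which does not react with this mild acyl donor and cannot be attacked by the alkoxide, protects itself as its salt, and acid then frees the carboxylic acid; no stereocentre is touched and the E alkene is retained.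

**Compound list**

1 | 2-isopropylanisole | COc1ccccc1C(C)C | starting material
2 | (3-isopropyl-2-methoxyphenyl)lithium | [Li]c1cccc(C(C)C)c1OC | intermediate
3 | 1-bromo-3-isopropyl-2-methoxybenzene | COc1c(Br)cccc1C(C)C | intermediate
4 | di-tert-butyl glutarate | CC(C)(C)OC(=O)CCCC(=O)OC(C)(C)C | starting material
5 | di-tert-butyl 2-(3-isopropyl-2-methoxyphenyl)pentanedioate (racemic) | COc1c(C(C)C)cccc1C(CCC(=O)OC(C)(C)C)C(=O)OC(C)(C)C | intermediate
6 | 2-(3-isopropyl-2-methoxyphenyl)pentanedioic acid (racemic) | COc1c(C(C)C)cccc1C(CCC(=O)O)C(=O)O | intermediate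
7 | 7-isopropyl-8-methoxy-4-oxo-1,2,3,4-tetrahydronaphthalene-1-carboxylic acid (racemic) | O=C1CCC(C(=O)O)c2c(OC)c(C(C)C)ccc21 | intermediate
8 | 7-isopropyl-8-methoxy-1,2,3,4-tetrahydronaphthalene-1-carboxylic acid (racemic) | OC(=O)C1CCCc2ccc(C(C)C)c(OC)c21 | intermediate
9 | 7-isopropyl-8-methoxy-1,2,3,4,6,8a-hexahydronaphthalene-1-carboxylic acid (racemic diastereomers) | OC(=O)C1CCCC2=CCC(C(C)C)=C(OC)C12 | intermediate
10 | 7-isopropyl-8-oxo-1,2,3,4,6,7,8,8a-octahydronaphthalene-1-carboxylic acid (stereoisomer mixture) | OC(=O)C1CCCC2=CCC(C(C)C)C(=O)C12 | intermediate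
11 | 7-isopropyl-8-oxo-1,2,3,4,5,6,7,8-octahydronaphthalene-1-carboxylic acid (racemic at C4; C7 labile) | OC(=O)C1CCCC2=C1C(=O)C(C(C)C)CC2 | intermediate
12 | tert-butyl 7-isopropyl-8-oxo-1,2,3,4,5,6,7,8-octahydronaphthalene-1-carboxylate (racemic at C4; C7 labile) | CC(C)(C)OC(=O)C1CCCC2=C1C(=O)C(C(C)C)CC2 | intermediate
13 | tert-butyl (1RS,7S,8R)-8-hydroxy-7-isopropyl-1,2,3,4,5,6,7,8-octahydronaphthalene-1-carboxylate (pair of C4 epimers) | CC(C)[C@@H]1CCC2=C(C(C(=O)OC(C)(C)C)CCC2)[C@@H]1O | intermediate
14 | iodomethylzinc alkoxide of 13 | CC(C)[C@@H]1CCC2=C(C(C(=O)OC(C)(C)C)CCC2)[C@@H]1O[Zn]CI | intermediate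
15 | tert-butyl (4RS,5R,6R,7S,10R)-6β-hydroxy-7β-isopropyl-5β,10β-methanodecalin-4-carboxylate (pair of C4 epimers) | CC(C)[C@@H]1CC[C@@]23CCCC(C(=O)OC(C)(C)C)[C@@]2(C3)[C@@H]1O | intermediate
16 | tert-butyl (4RS,5R,7S,10R)-7β-isopropyl-6-oxo-5β,10β-methanodecalin-4-carboxylate (pair of C4 epimers) | CC(C)[C@@H]1CC[C@@]23CCCC(C(=O)OC(C)(C)C)[C@@]2(C3)C1=O | intermediate
17 | lithium C5=C6 enolate of the ring-opened ketone (C4 epimers) | CC(C)[C@@H]1CC[C@@]2(C)CCCC(C(=O)OC(C)(C)C)C2=C1[O-].[Li+] | intermediate
18 | tert-butyl (7S,10R)-7-isopropyl-10-methyl-6-oxodecalin-4-carboxylate (C4 and C5 epimers) | CC(C)[C@@H]1CC[C@@]2(C)CCCC(C(=O)OC(C)(C)C)C2C1=O | intermediate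
19 | tert-butyl (1R,4aR,7S,8aS)-7-isopropyl-4a-methyl-8-oxodecahydronaphthalene-1-carboxylate | CC(C)[C@@H]1CC[C@@]2(C)CCC[C@@H](C(=O)OC(C)(C)C)[C@@H]2C1=O | intermediate
20 | tert-butyl (1R,4aR,7S,8R,8aS)-8-hydroxy-7-isopropyl-4a-methyldecahydronaphthalene-1-carboxylate | CC(C)[C@@H]1CC[C@@]2(C)CCC[C@@H](C(=O)OC(C)(C)C)[C@@H]2[C@@H]1O | intermediate
21 | potassium alkoxide of the C4 epimer of 20 (ester 4β axial) | CC(C)[C@@H]1CC[C@@]2(C)CCC[C@H](C(=O)OC(C)(C)C)[C@@H]2[C@@H]1[O-].[K+] | intermediate
22 | (4S,5S,6R,7S,10R)-eudesman-15,6β-olide | CC(C)[C@@H]1CC[C@@]2(C)CCC[C@H](C(=O)O3)[C@@H]2[C@@H]13 | intermediate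
23 | potassium (1S,4aR,7S,8R,8aS)-8-hydroxy-7-isopropyl-4a-methyldecahydronaphthalene-1-carboxylate | CC(C)[C@@H]1CC[C@@]2(C)CCC[C@H](C(=O)[O-])[C@@H]2[C@@H]1O.[K+] | intermediate
24 | 1-[(E)-cinnamoyl]imidazole | O=C(/C=C/c1ccccc1)n1ccnc1 | starting material
25 | dipotassium alkoxide carboxylate of 23 | CC(C)[C@@H]1CC[C@@]2(C)CCC[C@H](C(=O)[O-])[C@@H]2[C@@H]1[O-].[K+].[K+] | intermediate
26 | potassium salt of 27 | CC(C)[C@@H]1CC[C@@]2(C)CCC[C@H](C(=O)[O-])[C@@H]2[C@@H]1OC(=O)/C=C/c1ccccc1.[K+] | intermediate
27 | (1S,4aR,7S,8R,8aS)-7-isopropyl-4a-methyl-8-{[(E)-3-phenylprop-2-enoyl]oxy}decahydronaphthalene-1-carboxylic acid | CC(C)[C@@H]1CC[C@@]2(C)CCC[C@H](C(=O)O)[C@@H]2[C@@H]1OC(=O)/C=C/c1ccccc1 | target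

**Totals and risks**

Total step count: 14. Longest linear sequence: 14 steps (1 to 27).

Steps most likely to fail:

Step 8. Methylene transfer to the crowded tetrasubstituted alkene may be slow, and during a long reaction zinc iodide may strip the tert-butyl group or the C4-cis epimer may close to a lactone. Fallback: starting from 13, dibromocarbene (CHBr3, 50% aq NaOH, BnEt3NCl, CH2Cl2, 0 °C) is added instead; this electrophilic carbene reacts best with highly substituted alkenes and is drawn to the hydroxyl face by hydrogen bonding, which should give the 14,14-dibromocyclopropane F4. Removal of both bromines with Bu3SnH and AIBN (toluene, 80 °C) returns the route at 15.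

Step 7. Epimerisation at C7 may be too slow against reduction, so that the resolution is not dynamic, or the base may shift the enone double bond. Fallback: starting from 12, a base-free, reagent-controlled Corey–Bakshi–Shibata reduction ((S)-Me-CBS oxazaborolidine, catecholborane, toluene, −78 °C) fixes C6 only, with the alkenyl carbon C5 acting as the large group. It should give 13 mixed with its C7 epimer F1, and the mixture is taken through steps 8 and 9 as written, F1 giving the cyclopropane F2 and then the ketone F3. In step 10 the base stage equilibrates C7 next to the ketone, so both series meet at 19.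

Step 14. Acylation may occur at the carboxylate instead of the hindered alkoxide, with collapse of the mixed anhydride back to lactone 22, or the shielded axial oxygen may not react. Fallback: starting from 23, the carboxylate is alkylated with allyl bromide (DMF, rt) to the hydroxy allyl ester F5. The alcohol is then acylated under neutral conditions with (E)-cinnamoyl chloride, DMAP and pyridine (CH2Cl2, 0 °C to rt) to the diester F6. The allyl group is removed with Pd(PPh3)4 and morpholine (THF, rt), which gives 27.

Further compounds
F1 | step 7 | tert-butyl (1RS,7R,8R)-8-hydroxy-7-isopropyl-1,2,3,4,5,6,7,8-octahydronaphthalene-1-carboxylate (C7 epimer of 13) | CC(C)[C@H]1CCC2=C(C(C(=O)OC(C)(C)C)CCC2)[C@@H]1O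
F2 | step 7 | C7 epimer of cyclopropane 15 | CC(C)[C@H]1CC[C@@]23CCCC(C(=O)OC(C)(C)C)[C@@]2(C3)[C@@H]1O
F3 | step 7 | C7 epimer of cyclopropyl ketone 16 | CC(C)[C@H]1CC[C@@]23CCCC(C(=O)OC(C)(C)C)[C@@]2(C3)C1=O
F4 | step 8 | 14,14-dibromo derivative of 15 (dibromocyclopropane syn to OH) | CC(C)[C@@H]1CC[C@@]23CCCC(C(=O)OC(C)(C)C)[C@@]2(C3(Br)Br)[C@@H]1O
F5 | step 14 | allyl (1S,4aR,7S,8R,8aS)-8-hydroxy-7-isopropyl-4a-methyldecahydronaphthalene-1-carboxylate | CC(C)[C@@H]1CC[C@@]2(C)CCC[C@H](C(=O)OCC=C)[C@@H]2[C@@H]1O
F6 | step 14 | allyl ester of 27 | CC(C)[C@@H]1CC[C@@]2(C)CCC[C@H](C(=O)OCC=C)[C@@H]2[C@@H]1OC(=O)/C=C/c1ccccc1
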